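## Structural features

The target is an isoflavan-quinone: a chroman (benzo ring A fused to dihydropyran ring C) joined through the single bond C3–C1' to a 2,3-dimethoxy-1,4-benzoquinone (ring B; carbonyls at C2' and C5', methoxy groups at C3' and C4', hydrogen at C6'). Ring A carries four adjacent oxygens (O1 on C8a, OMe on C8, free OH on C7, OMe on C6) and one hydrogen, at C5. C3 is the only stereocentre (S). It has no stereogenic neighbour, lying between the C2 methylene ether, the benzylic C4 methylene and the quinone carbon C1', so its configuration must come from a reagent. The fragile groups are the methoxyquinone (electrophilic, easily reduced, and able to acidify the C3–H vinylogously) and the oxidation-prone 2,6-dimethoxyphenol of ring A; both are best revealed last. The real difficulty is to join two electron-rich rings of different oxygenation at a non-activated tertiary stereocentre and then raise only ring B to the quinone level, although ring A is itself a masked hydroquinone (O1 and the C6 methoxy are para). The key step exploits ring B: para oxygens at C2' and C5', hydrogen at C6' and the chromanyl group at C1' beside the C2' oxygen is the pattern of a chromium alkoxycarbene benzannulation. A terminal alkyne supplies C1' and C6', carbon monoxide C2', the carbene carbon C5' and a 1,2-dimethoxyvinyl group C3' and C4'.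

## Logic of the disconnections

26 ⇒ 24 (through 25). No skeletal bond is cut; the C7 O–H of 26 becomes an O–benzyl bond in 24. A free ring A phenol would not survive the oxidation that makes the quinone, and benzyl tolerates every earlier reagent. The demand is a debenzylation that does no lasting harm to ring B: hydrogenolysis passes through 25, so a mild reoxidation that spares the new phenol must follow in the same operation.

24 ⇒ 23. The C5' carbonyl is traced back to C5'–OCH3 and the C2' carbonyl to C2'–OH. This turns ring B into a robust benzene at the oxidation level that a benzannulation delivers. The demand is an oxidant that attacks only a free phenol, because ring A of 23 is a hydroquinone diether.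

23 ⇒ 16 + 21 (+ CO). Three ring B bonds are cut: C5'–C6', C1'–C2' and C2'–C3'. Ring B falls into a two-carbon alkyne, a three-carbon carbene ligand and one CO, and the C3 stereocentre is moved onto a small alkyne that can be made enantiopure. The demands are regioselective alkyne insertion (chromanyl next to the CO-derived carbon), CO insertion in preference to five-membered ring closure, and neutral conditions that leave C3 alone.

21 ⇒ 17 + 18. The bond between the carbene carbon and the vinyl carbon and the O–CH3 bond are cut. The complex then comes from a vinyl ether, the metal carbonyl and a methylating agent. The demand is a vinyllithium 19 that does not lose methoxide; this fixes the E geometry of 17.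

16 ⇒ 13 (through 15 and 14). The C≡C bond is cut and the terminal carbon removed, leaving a formyl group on C3. The demand is a one-carbon homologation that does not epimerise the α-stereocentre of 13, which also carries a β-aryloxy leaving group.

13 ⇒ 11 (through 12). Only the oxidation level of the C3 carbon substituent changes. The carboxylic acid is needed as the binding group for the hydrogenation catalyst, so reduction and mild reoxidation are accepted.

11 ⇒ 10. The C3–H and C4–H bonds are removed, restoring C3=C4. The stereocentre is thus derived from a flat, conjugated acid by catalytic asymmetric hydrogenation. The demand is high face selectivity and inertness of the benzyl ether.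

10 ⇒ 7 + 8 (through 9). O1–C2 and C3–C4 are cut. Ring C and the acrylate unit come from a salicylaldehyde and an acrylic ester in one annulation. The demand is an ester that cannot lactonise to a coumarin and is cleaved without base.

7 ⇒ 6. The C4a–CHO bond is cut. The demand is formylation strictly ortho to the phenol.

6 ⇒ 1 (through 5, 4, 3, 2). The C8a–O bond, the C–Br bond that precedes it and the O–benzyl bond are cut. The fourth oxygen of ring A is placed by bromination and boron-to-oxygen exchange. The demand is bromination para to a flanking methoxy group and not para to the central benzyloxy group.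

## Other disconnections considered

Alternative 1: The cut removes C3–C1' and C4–C4a together, so that C3 and C4 come from vinylboronate A2. Forward, ring B bromide A3 is lithiated and added to A2. The boronate complex meets ring A triflate A4 under Pd(OAc)2 and a Mandyphos ligand. The arylpalladium species of divalent palladium activates the vinyl group, the ring B aryl shifts from boron to C3 as palladium carries ring A to C4, and reductive elimination gives (S)-boronate A1. From A1, C2 would be added by Matteson homologation, followed by oxidation to the alcohol, removal of the methoxymethyl group, Mitsunobu closure of ring C, hydrogenolysis and oxidation.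
- In its favour: both arenes and the stereocentre are united in one catalytic enantioselective step, ring B arrives complete so no annulation regiochemistry arises, and no stoichiometric chromium is used.
- Against it here: A4 is an electron-rich, ortho-substituted triflate on a pentaoxygenated ring, which costs about three extra steps from 7 and should be slow in oxidative addition. The migrating aryl group carries an ortho benzyloxy group. The hindered secondary benzylic boronate A1 may homologate sluggishly or protodeboronate. Several operations after the key step serve only to close ring C.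
- Comparison: Alternative 1 is the better plan on convergence and on forming the stereocentre in the fragment union. It is the equal of the chosen plan in kind of stereocontrol (ligand-controlled catalysis) and roughly equal in step count. The chosen plan is stronger because ring C is closed early by a robust annulation and the stereocentre rests on a hydrogenation class with broad precedent.

Alternative 2: Only C3–C1' is cut in the skeleton; a temporary C4–O bond to the C2' oxygen is formed at the same time and cleaved later. Chromene A6 (about two operations from 6) would add to quinone A7 held on a chiral titanium TADDOLate made from TiCl2(OiPr)2. C3 of A6 attacks an unsubstituted quinone carbon, the C4 benzylic cation (stabilised by the para benzyloxy group) is captured by the neighbouring carbonyl oxygen, and tautomerisation gives cis-pterocarpan A5. Hydrogenolysis of A5 would cleave the benzylic C4–O bond and the benzyl ether together, and reoxidation would follow as in step 15.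
- In its favour: it is much the shortest route (about half the operations), the symmetry of A7 removes any regiochemical question, and ring B arrives with all oxygens at the right level.
- Against it here: the absolute configuration depends on a stoichiometric chiral Lewis acid whose selectivity for this chromene and quinone pair cannot be predicted. Cyclobutane ([2+2]) adducts and acid-induced oligomerisation of the electron-rich A6 are expected competitors. The enantiomeric purity of A5 would be harder to upgrade than that of crystalline acid 11.
- Comparison: Alternative 2 is the better plan on step economy and on the match between reagent and ring B pattern, and the equal of the chosen plan in regiochemical certainty. The chosen plan is preferred only for the security of the C3 configuration and because it needs no stoichiometric chiral reagent.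

Alternative 3: The cuts are C3–C4 and O1–C2. Salicyl alcohol A9 (from 7 by reduction) would be ionised by a chiral phosphoric acid to the ring A ortho-quinone methide. This adds (E)-enecarbamate A10 in an inverse-demand hetero-Diels–Alder reaction organised by hydrogen bonds to the catalyst, closing ring C as trans-2-aminoisoflavan A8. Reductive removal of the C2 nitrogen (Lewis acid, Et3SiH), hydrogenolysis and oxidation would finish the synthesis.
- In its favour: ring C, the C3–C4 bond and the stereocentre are formed in one metal-free catalytic step from two arenes of similar size, with a shorter longest linear sequence than the chosen plan.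
- Against it here: the quinone methide is unsubstituted at its methylene carbon, whereas highly selective acid-catalysed versions rely mainly on aryl-stabilised methides. A10 must be made as one geometric isomer. The later ionisation at C2 gives an oxocarbenium ion that can lose the benzylic C3 proton to an achiral 4H-chromene, so the stereocentre is at risk after it has been set.
- Comparison: Alternative 3 is the better plan on convergence and linear length, and the equal of the chosen plan in using catalytic asymmetric induction. The chosen plan keeps C3 away from cationic or enolisable situations once the alkyne is in place and is therefore judged safer for the configuration.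

Key step: step 13

Remark (assumption): commercial 1,2-dimethoxyethene is a cis/trans mixture and the E isomer 17 is taken from it by fractional distillation. The E isomer is used because its lithio derivative 19 has lithium syn to the β-methoxy group and cannot lose methoxide by anti elimination; the alkene geometry of 21 disappears when its β-carbon becomes aromatic C3'.

## Route

Step 1
Reactants: 1 2,6-dimethoxyphenol
Product: 2 2-(benzyloxy)-1,3-dimethoxybenzene
Conditions: BnBr, K2CO3, DMF, 60 °C
Reagents that add atoms: benzyl bromide, BrCc1ccccc1
Why: Williamson etherification; benzyl is chosen because it survives organolithiums, borane, homogeneous hydrogenation and the carbene chemistry and is removed by hydrogenolysis at the end.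

Step 2
Reactants: 2 2-(benzyloxy)-1,3-dimethoxybenzene
Product: 3 2-(benzyloxy)-4-bromo-1,3-dimethoxybenzene
Conditions: NBS, MeCN, 0 °C → rt
Reagents that add atoms: N-bromosuccinimide, O=C1CCC(=O)N1Br
Why: Electrophilic aromatic bromination; C4 is ortho to one methoxy group and para to the other, while C5 is only para to the central benzyloxy group, which is twisted out of conjugation, so monobromination at C4 is expected as for 1,2,3-trimethoxybenzene.

Step 3
Reactants: 3 2-(benzyloxy)-4-bromo-1,3-dimethoxybenzene
Product: 6 3-(benzyloxy)-2,4-dimethoxyphenol, via aryllithium 4 (not isolated), via lithium aryltrimethoxyborate 5 (not isolated)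
Conditions: n-BuLi, THF, −78 °C; B(OMe)3, −78 °C → rt; AcOH, 30 % H2O2, 0 °C → rt
Reagents that add atoms: n-butyllithium, [Li]CCCC (lithium of 4 and 5); trimethyl borate, COB(OC)OC (boron and methoxy groups of 5); hydrogen peroxide, OO (phenol oxygen of 6)
Why: Bromine–lithium exchange at −78 °C outruns benzylic deprotonation of the benzyl ether; borylation and peroxide-induced aryl migration from boron to oxygen place the fourth ring A oxygen with full positional control.

Step 4
Reactants: 6 3-(benzyloxy)-2,4-dimethoxyphenol
Product: 7 4-(benzyloxy)-2-hydroxy-3,5-dimethoxybenzaldehyde
Conditions: MgCl2, Et3N, (CH2O)n, MeCN, reflux; then 1 M HCl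
Reagents that add atoms: paraformaldehyde (formaldehyde), C=O
Why: Casnati–Skattebøl ortho-formylation; the magnesium phenoxide delivers formaldehyde to the only free ortho carbon and a second formaldehyde accepts hydride from the benzylic alkoxide, so no other ring position reacts.

Step 5
Reactants: 7 4-(benzyloxy)-2-hydroxy-3,5-dimethoxybenzaldehyde; 8 tert-butyl acrylate
Product: 9 tert-butyl 7-(benzyloxy)-6,8-dimethoxy-2H-chromene-3-carboxylate
Conditions: DABCO, CHCl3/H2O, rt → 40 °C
Reagents that add atoms: none
Why: Baylis–Hillman addition of the DABCO–acrylate zwitterion to the aldehyde, then conjugate addition of the phenoxide and elimination, closes the 2H-chromene (formation of O1–C2 and C3–C4); the tert-butyl ester suppresses lactonisation to a coumarin, and the same annulation is known for 3-methoxysalicylaldehydes.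

Step 6
Reactants: 9 tert-butyl 7-(benzyloxy)-6,8-dimethoxy-2H-chromene-3-carboxylate
Product: 10 7-(benzyloxy)-6,8-dimethoxy-2H-chromene-3-carboxylic acid
Conditions: TFA/CH2Cl2 (1:4), 0 °C → rt
Reagents that add atoms: none
Why: Acidolysis of the tert-butyl ester by loss of the tert-butyl cation; short exposure to dilute TFA should leave the aryl benzyl ether and the conjugated alkene intact.

Step 7
Reactants: 10 7-(benzyloxy)-6,8-dimethoxy-2H-chromene-3-carboxylic acid
Product: 11 (R)-7-(benzyloxy)-6,8-dimethoxychroman-3-carboxylic acid
Conditions: Ru(OAc)2[(S)-BINAP] (1 mol %), H2 (30 atm), MeOH, 40 °C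
Reagents that add atoms: none
Why: Noyori asymmetric hydrogenation of an α,β-unsaturated acid; the carboxylate binds divalent ruthenium and H2 is added to one face of C3=C4 inside the chiral diphosphine pocket, which sets C3, and the (S)-ligand is assigned to the (R)-acid by analogy with tiglic acid (same cis relation of β-substituent and α-carbon substituent), to be verified by chiral HPLC; the benzyl ether is inert to this homogeneous catalyst.

Step 8
Reactants: 11 (R)-7-(benzyloxy)-6,8-dimethoxychroman-3-carboxylic acid
Product: 12 (S)-[7-(benzyloxy)-6,8-dimethoxychroman-3-yl]methanol
Conditions: BH3·SMe2, THF, 0 °C → rt; then H2O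
Reagents that add atoms: none
Why: Borane reduction of a carboxylic acid through the acyloxyborane, without enolisation; the descriptor changes from R to S only because CH2OH ranks below C2, and no bond at C3 is touched.

Step 9
Reactants: 12 (S)-[7-(benzyloxy)-6,8-dimethoxychroman-3-yl]methanol
Product: 13 (R)-7-(benzyloxy)-6,8-dimethoxychroman-3-carbaldehyde
Conditions: Dess–Martin periodinane, CH2Cl2, 0 °C → rt
Reagents that add atoms: none
Why: Dess–Martin oxidation under near-neutral, amine-free conditions, chosen because 13 can epimerise by enolisation or by reversible β-elimination of the aryloxide; the crude aldehyde is used at once.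

Step 10
Reactants: 13 (R)-7-(benzyloxy)-6,8-dimethoxychroman-3-carbaldehyde
Product: 14 (S)-7-(benzyloxy)-3-(2,2-dibromovinyl)-6,8-dimethoxychroman
Conditions: CBr4, PPh3, CH2Cl2, ylide pre-formed at 0 °C, aldehyde added at −78 → 0 °C
Reagents that add atoms: carbon tetrabromide, BrC(Br)(Br)Br
Why: Ramirez dibromo-olefination (first stage of the Corey–Fuchs sequence); the weakly basic ylide Ph3P=CBr2 undergoes a Wittig reaction faster than it can deprotonate C3, so the configuration should be kept.

Step 11
Reactants: 14 (S)-7-(benzyloxy)-3-(2,2-dibromovinyl)-6,8-dimethoxychroman
Product: 16 (S)-7-(benzyloxy)-3-ethynyl-6,8-dimethoxychroman, via lithium acetylide 15 (not isolated)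
Conditions: n-BuLi (2.1 equiv), THF, −78 °C; then H2O
Reagents that add atoms: n-butyllithium, [Li]CCCC (lithium of 15)
Why: Second stage of the Corey–Fuchs sequence: bromine–lithium exchange, Fritsch–Buttenberg–Wiechell 1,2-shift with loss of LiBr, deprotonation to the acetylide and protonation; the propargylic C3–H is not acidic enough to be removed at −78 °C.

Step 12
Reactants: 17 (E)-1,2-dimethoxyethene; 18 chromium hexacarbonyl
Product: 21 pentacarbonyl{[(E)-1,2-dimethoxyvinyl](methoxy)carbene}chromium, via vinyllithium 19 (not isolated), via lithium acylchromate 20 (not isolated)
Conditions: t-BuLi, THF, −78 °C; Cr(CO)6, THF, −78 → 0 °C; then Me3OBF4, CH2Cl2, 0 °C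
Reagents that add atoms: tert-butyllithium, [Li]C(C)(C)C (lithium of 19 and 20); trimethyloxonium tetrafluoroborate, C[O+](C)C.F[B-](F)(F)F (O-methyl group of 21)
Why: Fischer carbene synthesis: α-lithiation of the enol ether (lithium syn to the β-methoxy group), addition to a CO ligand of zerovalent chromium and O-methylation of the acylchromate, as for other α-alkoxyvinyllithiums; the product is kept cold under argon and used promptly.

Step 13
Reactants: 16 (S)-7-(benzyloxy)-3-ethynyl-6,8-dimethoxychroman; 21 pentacarbonyl{[(E)-1,2-dimethoxyvinyl](methoxy)carbene}chromium
Product: 23 6-[(S)-7-(benzyloxy)-6,8-dimethoxychroman-3-yl]-2,3,4-trimethoxyphenol, via tricarbonylchromium phenol complex 22 (not isolated)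
Conditions: 21 (1.5 equiv), THF (0.05 M), 50 °C, Ar; then air, daylight, Et2O, rt
Reagents that add atoms: none
Why: Proposed new method: a 1,2-dialkoxyvinyl(alkoxy)carbene complex has not been used in this benzannulation, the closest known reaction type being the Dötz reaction of alkenyl-, dihydropyranyl- and furyl(alkoxy)carbene chromium complexes with terminal alkynes, and 21 carries the same Cr=C–C=C array with only donor groups added. Thermal loss of a cis CO ligand, which the syn β-methoxy oxygen can assist by chelation, frees a site for 16; alkyne insertion into Cr=C joins the former carbene carbon to the CH terminus (C5'–C6'), CO insertion gives an η4-vinylketene (C1'–C2'), and the ketene carbon then bonds to the methoxy-bearing vinyl terminus (C2'–C3'). Ring B is thus closed by a thermal six-electron electrocyclisation of a dienylketene, and the resulting cyclohexa-2,4-dienone enolises to the phenol, held first as its Cr(CO)3 complex 22 and released by air and light. The selectivity needed is regiochemical, the chromanyl group having to end next to the CO-derived carbon, and it is secured by the size difference between this secondary alkyl group and hydrogen, which keeps the bulkier alkyne terminus away from the former carbene carbon during insertion. The second demand is CO insertion in preference to five-membered ring closure, for which chromium, THF and moderate temperature are the conditions that favour phenols from alkenyl complexes. No stereocentre is created, since the sp3 carbon of the dienone and the alkene geometry of 21 both vanish on aromatisation. C3 of 16 is propargylic but has no carbonyl activation and the medium is neutral, so it should pass through unchanged.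

Step 14
Reactants: 23 6-[(S)-7-(benzyloxy)-6,8-dimethoxychroman-3-yl]-2,3,4-trimethoxyphenol
Product: 24 5-[(S)-7-(benzyloxy)-6,8-dimethoxychroman-3-yl]-2,3-dimethoxy-1,4-benzoquinone
Conditions: PhI(OAc)2, MeCN/H2O (4:1), 0 °C
Reagents that add atoms: water, O
Why: Oxidative demethylation of a para-methoxyphenol by trivalent iodine: ligand exchange at the phenol oxygen, attack of water at the methoxy-bearing para carbon and loss of methanol from the hemiketal; the reagent needs a free phenol, so the fully etherified ring A is spared, which a one-electron oxidant such as (NH4)2Ce(NO3)6 would not guarantee.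

Step 15
Reactants: 24 5-[(S)-7-(benzyloxy)-6,8-dimethoxychroman-3-yl]-2,3-dimethoxy-1,4-benzoquinone
Product: 26 5-[(S)-7-hydroxy-6,8-dimethoxychroman-3-yl]-2,3-dimethoxy-1,4-benzoquinone (the target), via hydroquinone 25 (not isolated)
Conditions: H2 (1 atm), Pd/C (10 %), EtOAc, rt; filtration; then air, SiO2, EtOAc, rt
Reagents that add atoms: none
Why: Hydrogenolysis of the aryl benzyl ether, during which the quinone is reduced to the hydroquinone, followed by autoxidation of the electron-rich 2,3-dimethoxyhydroquinone in air on silica; no base is present, so the C3–H next to ring B and the ring A phenol should both be preserved.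

## Compound list

1 | 2,6-dimethoxyphenol | COc1cccc(OC)c1O | starting material
2 | 2-(benzyloxy)-1,3-dimethoxybenzene | COc1cccc(OC)c1OCc1ccccc1 | intermediate
3 | 2-(benzyloxy)-4-bromo-1,3-dimethoxybenzene | COc1ccc(Br)c(OC)c1OCc1ccccc1 | intermediate
4 | [3-(benzyloxy)-2,4-dimethoxyphenyl]lithium | [Li]c1ccc(OC)c(OCc2ccccc2)c1OC | intermediate
5 | lithium [3-(benzyloxy)-2,4-dimethoxyphenyl]trimethoxyborate | [Li+].CO[B-](OC)(OC)c1ccc(OC)c(OCc2ccccc2)c1OC | intermediate
6 | 3-(benzyloxy)-2,4-dimethoxyphenol | Oc1ccc(OC)c(OCc2ccccc2)c1OC | intermediate
7 | 4-(benzyloxy)-2-hydroxy-3,5-dimethoxybenzaldehyde | O=Cc1cc(OC)c(OCc2ccccc2)c(OC)c1O | intermediate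
8 | tert-butyl acrylate | C=CC(=O)OC(C)(C)C | starting material
9 | tert-butyl 7-(benzyloxy)-6,8-dimethoxy-2H-chromene-3-carboxylate | CC(C)(C)OC(=O)C1=Cc2cc(OC)c(OCc3ccccc3)c(OC)c2OC1 | intermediate
10 | 7-(benzyloxy)-6,8-dimethoxy-2H-chromene-3-carboxylic acid | OC(=O)C1=Cc2cc(OC)c(OCc3ccccc3)c(OC)c2OC1 | intermediate
11 | (R)-7-(benzyloxy)-6,8-dimethoxychroman-3-carboxylic acid | OC(=O)[C@H]1COc2c(cc(OC)c(OCc3ccccc3)c2OC)C1 | intermediate
12 | (S)-[7-(benzyloxy)-6,8-dimethoxychroman-3-yl]methanol | OC[C@H]1COc2c(cc(OC)c(OCc3ccccc3)c2OC)C1 | intermediate
13 | (R)-7-(benzyloxy)-6,8-dimethoxychroman-3-carbaldehyde | O=C[C@H]1COc2c(cc(OC)c(OCc3ccccc3)c2OC)C1 | intermediate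
14 | (S)-7-(benzyloxy)-3-(2,2-dibromovinyl)-6,8-dimethoxychroman | BrC(Br)=C[C@H]1COc2c(cc(OC)c(OCc3ccccc3)c2OC)C1 | intermediate
15 | lithium acetylide of 16, {[(S)-7-(benzyloxy)-6,8-dimethoxychroman-3-yl]ethynyl}lithium | [Li]C#C[C@H]1COc2c(cc(OC)c(OCc3ccccc3)c2OC)C1 | intermediate
16 | (S)-7-(benzyloxy)-3-ethynyl-6,8-dimethoxychroman | C#C[C@H]1COc2c(cc(OC)c(OCc3ccccc3)c2OC)C1 | intermediate
17 | (E)-1,2-dimethoxyethene | CO/C=C/OC | starting material
18 | chromium hexacarbonyl | O=C=[Cr](=C=O)(=C=O)(=C=O)(=C=O)=C=O | starting material
19 | (E)-1,2-dimethoxyvinyllithium | CO/C=C(/OC)[Li] | intermediate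
20 | lithium pentacarbonyl[(E)-2,3-dimethoxyacryloyl]chromate | CO/C=C(/OC)C([O-])=[Cr](=C=O)(=C=O)(=C=O)(=C=O)=C=O.[Li+] | intermediate
21 | pentacarbonyl{[(E)-1,2-dimethoxyvinyl](methoxy)carbene}chromium | CO/C=C(/OC)C(OC)=[Cr](=C=O)(=C=O)(=C=O)(=C=O)=C=O | intermediate
22 | tricarbonyl(η6-arene)chromium complex of 23, metal on ring B (SMILES written as the arene and the Cr(CO)3 fragment joined by a dot) | COc1cc([C@H]2COc3c(cc(OC)c(OCc4ccccc4)c3OC)C2)c(O)c(OC)c1OC.O=C=[Cr](=C=O)=C=O | intermediate
23 | 6-[(S)-7-(benzyloxy)-6,8-dimethoxychroman-3-yl]-2,3,4-trimethoxyphenol | COc1cc([C@H]2COc3c(cc(OC)c(OCc4ccccc4)c3OC)C2)c(O)c(OC)c1OC | intermediate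
24 | 5-[(S)-7-(benzyloxy)-6,8-dimethoxychroman-3-yl]-2,3-dimethoxy-1,4-benzoquinone | COC1=C(OC)C(=O)C([C@H]2COc3c(cc(OC)c(OCc4ccccc4)c3OC)C2)=CC1=O | intermediate
25 | (S)-2-(7-hydroxy-6,8-dimethoxychroman-3-yl)-5,6-dimethoxybenzene-1,4-diol | COc1c(O)cc([C@H]2COc3c(cc(OC)c(O)c3OC)C2)c(O)c1OC | intermediate
26 | 5-[(S)-7-hydroxy-6,8-dimethoxychroman-3-yl]-2,3-dimethoxy-1,4-benzoquinone (CNP0121136.1) | COC1=C(OC)C(=O)C([C@H]2COc3c(cc(OC)c(O)c3OC)C2)=CC1=O | target

## Step count and least certain steps

Total step count: 15 (steps 1–11 to alkyne 16, step 12 to carbene complex 21, steps 13–15). Longest linear sequence: 14 steps (1–11, 13, 14, 15).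

Step 13 (key step, together with the supply of 21 in step 12 on which it depends). Three processes may go wrong. After alkyne insertion the donor-rich dimethoxyvinyl unit may slow CO insertion, so that five-membered ring closure or furan formation competes with benzannulation. The electron-rich complex 21 may decompose by hydrolysis or oxidation before CO loss, or 19 may lose methoxide during its formation. The terminal alkyne may oligomerise at the metal. Fallback with known chemistry (Moore rearrangement): setting out from 16, deprotonation with n-BuLi (THF, −78 °C) regenerates 15, which is added to dimethyl squarate (3,4-dimethoxycyclobut-3-ene-1,2-dione) to give the 4-alkynyl-4-hydroxy-2,3-dimethoxycyclobutenone F1. Heating F1 in p-xylene at reflux opens the four-membered ring to an alkynyl vinylketene, which closes onto the alkyne and transfers the hydroxyl hydrogen. This should give the 2,3-dimethoxy-5-substituted quinone, that is 24, where the route is rejoined; steps 12 to 14 are then not needed.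

Step 7. The risk is insufficient face selectivity, or hydrogen delivery to the opposite face, since the ligand sense is assigned by analogy only. Fallback: from 10, non-selective hydrogenation with [Ir(cod)(PCy3)(py)]PF6 and H2 in CH2Cl2 gives the racemic chroman-3-carboxylic acid F2. F2 is resolved by crystallisation of a diastereomeric 1-phenylethylammonium salt F3 (whichever amine antipode precipitates the (R)-acid is taken). Acidification returns to 11.

Step 5. The risk is slow initiation with the hindered, electron-rich aldehyde, so that polymerisation of 8 or coumarin formation takes over. Fallback: from 7, acrolein and K2CO3 in 1,4-dioxane at reflux (oxa-Michael addition, intramolecular aldol condensation) give the chromene-3-carbaldehyde F4. Pinnick oxidation (NaClO2, NaH2PO4, 2-methylbut-2-ene, t-BuOH/H2O) then gives 10 directly, bypassing 9 and step 6 at no cost in steps.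

Step 10. The risk is erosion of the C3 configuration of 13 through enolisation or reversible β-elimination and re-addition of the aryloxide during olefination. Fallback: from 13, Colvin homologation with lithiated trimethylsilyldiazomethane (Me3SiCHN2, LDA, THF, −78 °C → rt) adds to the aldehyde at low temperature, loses trimethylsilanolate and dinitrogen, and rearranges the alkylidene carbene by 1,2-hydrogen shift. This returns at 16 in one step and omits 14 and 15; no new compound is made (F0).

Step 15. The risk is incomplete reoxidation of 25, or oxidative coupling of the newly freed ring A phenol under the aerobic conditions. Fallback: from 24, Lewis-acid debenzylation with BCl3 and pentamethylbenzene as cation scavenger (CH2Cl2, −78 °C) gives 26 directly without passing through 25; no new compound is made (F0).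

## Further compounds

F1 | step 13 | 4-{[(S)-7-(benzyloxy)-6,8-dimethoxychroman-3-yl]ethynyl}-4-hydroxy-2,3-dimethoxycyclobut-2-en-1-one (both epimers at the carbinol carbon) | COC1=C(OC)C(O)(C#C[C@H]2COc3c(cc(OC)c(OCc4ccccc4)c3OC)C2)C1=O
F2 | step 7 | rac-7-(benzyloxy)-6,8-dimethoxychroman-3-carboxylic acid | OC(=O)C1COc2c(cc(OC)c(OCc3ccccc3)c2OC)C1
F3 | step 7 | 1-phenylethylammonium (R)-7-(benzyloxy)-6,8-dimethoxychroman-3-carboxylate (hand of the amine not drawn) | [O-]C(=O)[C@H]1COc2c(cc(OC)c(OCc3ccccc3)c2OC)C1.CC([NH3+])c1ccccc1
F4 | step 5 | 7-(benzyloxy)-6,8-dimethoxy-2H-chromene-3-carbaldehyde | O=CC1=Cc2cc(OC)c(OCc3ccccc3)c(OC)c2OC1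
F0 | step 10 | none | none
F0 | step 15 | none | none
A1 | alternative 1 | pinacol (S)-1-[2,5-bis(benzyloxy)-3,4-dimethoxyphenyl]-2-[4-(benzyloxy)-3,5-dimethoxy-2-(methoxymethoxy)phenyl]ethylboronate | CC1(C)OB(OC1(C)C)[C@@H](Cc1cc(OC)c(OCc2ccccc2)c(OC)c1OCOC)c1cc(OCc2ccccc2)c(OC)c(OC)c1OCc1ccccc1
A2 | alternative 1 | vinylboronic acid pinacol ester | C=CB1OC(C)(C)C(C)(C)O1
A3 | alternative 1 | 1,4-bis(benzyloxy)-5-bromo-2,3-dimethoxybenzene | Brc1cc(OCc2ccccc2)c(OC)c(OC)c1OCc1ccccc1
A4 | alternative 1 | 4-(benzyloxy)-3,5-dimethoxy-2-(methoxymethoxy)phenyl trifluoromethanesulfonate | COCOc1c(OS(=O)(=O)C(F)(F)F)cc(OC)c(OCc2ccccc2)c1OC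
A5 | alternative 2 | (6aS,11aS)-3-(benzyloxy)-2,4,9,10-tetramethoxypterocarpan-8-ol (cis) | COc1c(OC)c2c(cc1O)[C@H]1COc3c(OC)c(OCc4ccccc4)c(OC)cc3[C@H]1O2
A6 | alternative 2 | 7-(benzyloxy)-6,8-dimethoxy-2H-chromene | C1=Cc2cc(OC)c(OCc3ccccc3)c(OC)c2OC1
A7 | alternative 2 | 2,3-dimethoxy-1,4-benzoquinone | COC1=C(OC)C(=O)C=CC1=O
A8 | alternative 3 | benzyl N-{(2R,3S)-7-(benzyloxy)-3-[2,5-bis(benzyloxy)-3,4-dimethoxyphenyl]-6,8-dimethoxychroman-2-yl}carbamate (trans) | O=C(OCc1ccccc1)N[C@@H]1Oc2c(cc(OC)c(OCc3ccccc3)c2OC)C[C@H]1c1cc(OCc2ccccc2)c(OC)c(OC)c1OCc1ccccc1
A9 | alternative 3 | 3-(benzyloxy)-6-(hydroxymethyl)-2,4-dimethoxyphenol | OCc1cc(OC)c(OCc2ccccc2)c(OC)c1O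
A10 | alternative 3 | benzyl N-{(E)-2-[2,5-bis(benzyloxy)-3,4-dimethoxyphenyl]ethenyl}carbamate | O=C(OCc1ccccc1)N/C=C/c1cc(OCc2ccccc2)c(OC)c(OC)c1OCc1ccccc1
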